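Tuesday's run, at its first reading after 1.33 h, holds 46.7 % J and 43.0 % G, so 10.3 % of the charged G has gone elsewhere.

| setting | Tuesday's | flask |
|---|---|---|
| G | 2 M | 2.0 M |
| D | 1 equiv | 2.00 equiv |
| Z | 0.40 M | 0.400 M |
| remark | run made earlier |  |
| time |  | 3.0 d |
| volume of the second phase over the first |  | 2.0 |

Tuesday's run (percent of the G charged)

| time / h | J / % | G / % |
|---|---|---|
| 1.33 | 46.7 | 43.0 |
| 4.00 | 73.3 | 10.4 |
| 6.00 | 77.4 | 4.6 |
| 10.0 | 76.7 | 0.5 |
| 15.0 | 73.6 | 0.4 |

(scatter of a reading: 0.5 percentage points)

- in the second phase: D; everything else is in the first
- charges count per volume of the first phase; a concentration in a rate is the amount of a species over the volume of its own phase; every rate counts per litre of the first phase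
- the earlier runs hold the two phases in the same ratio of volumes as the flask asked about

* time, not beyond 3.0 d, at which the flask holds most J
* the amount of J, in percent of the G charged, at that time
* the first time at which J reaches 26 %, in the same percent

Two rates carry this problem: that of G going to J and that of G going elsewhere. Their ratio S, read from Tuesday's amounts, is 4.53, the J made per G lost elsewhere, a selectivity factor. This reckoning takes the J path as first order in D and supposes that the loss runs through Z. With the passage of D between the phases treated as an equilibrium at the same volume ratio, the reagent reaching the first phase follows the charge of D, and S follows that charge over [Z]. The flask asked about has 2.00 equiv of D against Tuesday's 1 equiv, at equal G and Z, so this reckoning puts S at 9.07 and gives J, with whatever comes from it, 90.1 % of the G. The added D should also hasten G, moving Tuesday's highest reading, at 6.00 h, to about 0.125 d, so this reckoning expects a top of J a little under 90.1 % there.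

The forecast says 78.2 % at 0.29 d, with the asked level reached at 0.6 h, holding that “Doubling D therefore changes little”.

The flask gives 87.6 % at 0.127 d, and reaches the asked level at 0.392 h, with L at 9.70 % at the best time.

    Q ⇌ D, rate k1*([Q] - [D]/K1) per volume of the first phase (partition coefficient = 0.620, kL = 1.07 /h)
    G + Q → J (k = 2.38 /M/h)
    G + Z → L (k = 0.433 /M/h)
    J ⇌ E (K = 0.880, k = 0.0114 /h)
    Q → X (k = 0.0314 /h)

S is k2[Q] over k3[Z], and the conversion of G + Z into L costs this flask 9.1 percentage points of its highest J: without that step the run reaches 96.7 % against 87.6 %.

For the neighbour with 0.50 M of G, at the same equivalents and the same Z, the reckoning puts S at 2.27, which leaves 69.4 % for J and what comes from it. Computed, that neighbour tops at 73.1 % of J and ends with 22.1 % of L, so the reckoning gives the right direction but overstates the loss there.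

(All runs are simulated from invented constants, and the scatter is random.)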